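Ring B is disconnected at O1–B6. B6 is a tertiary allylic ether carbon bonded to diene carbon D4, so it can come from the D4=B6 alkene of a geranyl unit. In one operation, electrophilic selenium on that alkene triggers 6-exo attack of the B2 hydroxyl at B6: the tetrahydropyran closes, B6 is set relative to B3, and the selenide left at D4, whose only β-hydrogens sit on D3, is poised for syn-elimination into conjugation with D1=D2. The precursor is the skipped (E,E)-diene bromohydrin with ring A complete; its ring A tertiary hydroxyl, cis to the side chain, is silylated to block a cineole-type closure onto D1.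

Key step: step 11

Labels: ring A is the cyclohexane and keeps the limonene numbering (C1 = C(CH3)(O), C2 = CHBr, C4 = the CH that carries the side chain). Ring B is the tetrahydropyran O1, B2 = C(CH3)2, B3 = CHBr, B6 = C(CH3). The diene carbons are D1 (on ring A C4, bearing CH3), D2, D3 and D4 (on B6). In the geranyl fragment, C6 is the carbon that becomes B3.

Remark: the triethylsilyl ether on the ring A C1 oxygen, installed in step 3, is a spectator kept until step 13; it shuts off epoxide formation in step 7 and ether formation from that oxygen in step 11.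

Step 1
Reactants: 1 (S)-(−)-limonene
Product: 2 (4S)-limonene 1,2-oxide (both epoxide diastereomers)
Conditions: mCPBA (1.0 equiv), CH2Cl2, 0 °C
Reagents that add atoms: mCPBA, OOC(=O)c1cccc(Cl)c1
Why: Prilezhaev epoxidation is selective for the more electron-rich trisubstituted ring alkene over the 1,1-disubstituted isopropenyl alkene, and facial control is not needed because step 2 is stereoconvergent.

Step 2
Reactants: 2 (4S)-limonene 1,2-oxide (both epoxide diastereomers)
Product: 3 (1R,2R,4S)-limonene-1,2-diol (trans-diaxial diol; C1–OH cis and C2–OH trans to the isopropenyl group)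
Conditions: H2SO4 (0.1 M aq), THF, 0 °C to rt
Reagents that add atoms: water, O
Why: Acid-catalysed epoxide hydrolysis under trans-diaxial (Fürst–Plattner) control opens the epoxide lying trans to the isopropenyl group at C1 and the cis epoxide at C2, so both converge on the same diaxial diol while C4 stays as in limonene.

Step 3
Reactants: 3 (1R,2R,4S)-limonene-1,2-diol
Product: 4 bis(triethylsilyl) ether of 3
Conditions: Et3SiOTf (2.5 equiv), 2,6-lutidine (4 equiv), CH2Cl2, −78 to 0 °C
Reagents that add atoms: triethylsilyl triflate, CC[Si](CC)(CC)OS(=O)(=O)C(F)(F)F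
Why: Silylation with a silyl triflate and a hindered pyridine base is reactive enough for the tertiary axial hydroxyl and masks both oxygens for the strongly basic step 5.

Step 4
Reactants: 4 bis(triethylsilyl) ether of 3
Product: 5 methyl ketone, 1-[(1S,3R,4R)-4-methyl-3,4-bis(triethylsilyloxy)cyclohexyl]ethanone
Conditions: O3, CH2Cl2/MeOH, −78 °C; then Me2S, −78 °C to rt
Reagents that add atoms: ozone, [O-][O+]=O
Why: Ozonolysis with reductive work-up cleaves the only C=C bond to the methyl ketone, and in the absence of base the acetyl group stays equatorial at C4.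

Step 5
Reactants: 5 methyl ketone
Product: 7 (1R,2R,4S)-4-ethynyl-1-methyl-1,2-bis(triethylsilyloxy)cyclohexane, via enol phosphate 6 (not isolated)
Conditions: LiN(i-Pr)2 (1.1 equiv), THF, −78 °C; ClP(O)(OEt)2, −78 °C to rt; then added to LiN(i-Pr)2 (2.3 equiv), THF, −78 °C to rt; then H2O
Reagents that add atoms: none
Why: In the enol phosphate route from a methyl ketone to a terminal alkyne, kinetic deprotonation at the methyl group, O-phosphorylation to 6 and elimination with excess amide base give the alkyne without enolisation towards the ring carbon C4.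

Step 6
Reactants: 7 bis-silylated alkyne
Product: 8 (1R,2R,5S)-5-ethynyl-2-methyl-2-(triethylsilyloxy)cyclohexan-1-ol (C2–OH axial and free, C1–O still silylated)
Conditions: PPTS (0.2 equiv), MeOH/CH2Cl2 (1:4), 0 °C, stopped when 7 is consumed
Reagents that add atoms: none
Why: Acid-catalysed methanolysis of silyl ethers is governed by steric access to oxygen, so the secondary ether at C2 should be cleaved well before the tertiary ether at C1.

Step 7
Reactants: 8 secondary alcohol
Product: 9 {[(1R,2S,4S)-2-bromo-4-ethynyl-1-methylcyclohexyl]oxy}triethylsilane (C2–Br equatorial, cis to the C1 oxygen)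
Conditions: PPh3 (3 equiv), CBr4 (2.5 equiv), 2,6-lutidine (1 equiv), toluene, 0 to 60 °C
Reagents that add atoms: carbon tetrabromide, BrC(Br)(Br)Br
Why: In this Appel reaction the axial oxyphosphonium group at C2 is displaced by bromide from the opposite face (SN2, inversion) to give the equatorial bromide cis to the C1 oxygen, and because that oxygen is silylated the epoxide closure that a free trans-diaxial diol would undergo (net retention) is shut off.

Step 8
Reactants: 10 geranyl acetate
Product: 11 (6R)-6,7-epoxygeranyl acetate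
Conditions: D-fructose-derived Shi ketone (0.3 equiv), KHSO5 (as 2KHSO5·KHSO4·K2SO4), K2CO3, Bu4NHSO4 (cat), MeCN/CH2(OMe)2/aq Na2B4O7 buffer, 0 °C
Reagents that add atoms: potassium peroxymonosulfate, [K+].[O-]S(=O)(=O)OO
Why: In this Shi epoxidation the chiral dioxirane attacks the electron-rich 6,7-alkene (the 2,3-alkene is deactivated by the allylic acetate) through a spiro transition state that delivers oxygen to the face giving the 6R epoxide.

Step 9
Reactants: 11 (6R)-6,7-epoxygeranyl acetate
Product: 12 (2E,6S)-6-bromo-7-hydroxy-3,7-dimethyloct-2-en-1-yl acetate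
Conditions: Li2NiBr4 (0.4 M in THF, 1.5 equiv), THF, 0 °C to rt; then pH 7 buffer
Reagents that add atoms: dilithium tetrabromonickelate (divalent nickel), [Li+].[Li+].[Ni+2].[Br-].[Br-].[Br-].[Br-]
Why: Soft bromide from Li2NiBr4 opens the epoxide by SN2 attack at the less substituted carbon C6 with inversion, giving the 6S secondary bromide and the tertiary alcohol, since no strong acid is present to divert attack to the tertiary carbon.

Step 10
Reactants: 9 bromo alkyne (ring A fragment); 12 bromohydrin acetate
Product: 15 skipped (E,E)-diene bromohydrin with the ring A C1 oxygen silylated, via alkenylalane 13 (not isolated), via aluminium alkoxide 14 (not isolated)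
Conditions: 9, AlMe3 (2.5 equiv), Cp2ZrCl2 (0.25 equiv), CH2Cl2, 0 °C to rt; 12 pre-treated with AlMe3 (1.05 equiv), THF, −20 °C; combined, Pd(PPh3)4 (5 mol%), THF, rt; aq KNaC4H4O6 work-up
Reagents that add atoms: trimethylaluminium, C[Al](C)C
Why: Negishi carboalumination adds CH3 and Al syn across the alkyne with Al at the terminal carbon, and Pd-catalysed allylation of the resulting E alkenylalane (Negishi coupling) with the geranyl-type acetate at its primary terminus keeps both alkene geometries, the hydroxyl of 12 being masked in the flask as its aluminium alkoxide.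

Step 11
Reactants: 15 skipped (E,E)-diene bromohydrin with the ring A C1 oxygen silylated
Product: 16 D4 phenylselenide of the cyclised skeleton (B3 S, B6 R, D4 S)
Conditions: N-(phenylseleno)phthalimide (1.2 equiv), CSA (0.1 equiv), CH2Cl2, −20 to 0 °C
Reagents that add atoms: N-(phenylseleno)phthalimide, O=C1c2ccccc2C(=O)N1[Se]c1ccccc1
Why: Acid-activated N-(phenylseleno)phthalimide transfers PhSe+ reversibly to the trisubstituted alkenes, and the seleniranium ion on D4=B6 is opened at its tertiary carbon B6 by the B2 hydroxyl anti to selenium, forming O1–B6 and D4–Se. The closest known reaction type is phenylselenoetherification of a tertiary alkenol to a ditertiary cyclic ether. Ring B closes in the 6-exo-trig (Markovnikov) mode. B6 is set by 1,4-induction from B3 through a chair transition state with bromine equatorial, the smaller B6 methyl axial and the selenium-bridged branch equatorial, which places the branch trans to bromine (B6 R), while D4 (S, transient) follows from stereospecific anti addition across the E alkene. The step needs chemoselectivity between two trisubstituted alkenes and two tertiary oxygens: only the B2 hydroxyl is free, the ring A C1 oxygen is silylated so that the D1=D2 seleniranium ion has no partner, and reversible selenium transfer should funnel material to 16.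

Step 12
Reactants: 16 D4 phenylselenide
Product: 18 (E,E)-diene with the ring A C1 oxygen silylated, via selenoxide 17 (not isolated)
Conditions: mCPBA (1.05 equiv), CH2Cl2, −78 °C; then i-Pr2NH (3 equiv), −78 °C to rt
Reagents that add atoms: none
Why: Selenide oxidation followed by selenoxide syn-elimination can only take a hydrogen from D3, the sole β-carbon bearing hydrogen, and the allylic C–H and the developing conjugation with D1=D2 favour the E D3=D4 alkene.

Step 13
Reactants: 18 (E,E)-diene with the ring A C1 oxygen silylated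
Product: 19 target CNP0199463.2
Conditions: Bu4NF (1.5 equiv), AcOH (1.5 equiv), THF, 0 °C to rt
Reagents that add atoms: none
Why: Fluoride-induced cleavage of the Si–O bond under acetic acid buffering frees the ring A tertiary hydroxyl without ionising the tertiary dienylic ether at B6 or eliminating the equatorial bromides.

Compound list
1 | (S)-(−)-limonene, (4S)-1-methyl-4-(prop-1-en-2-yl)cyclohex-1-ene | CC(=C)[C@@H]1CC=C(C)CC1 | starting material
2 | (4S)-limonene 1,2-oxide, mixture of the two epoxide diastereomers (C1 and C2 not defined) | CC(=C)[C@H]1CCC2(C)OC2C1 | intermediate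
3 | (1R,2R,4S)-1-methyl-4-(prop-1-en-2-yl)cyclohexane-1,2-diol | CC(=C)[C@H]1CC[C@@](C)(O)[C@H](O)C1 | intermediate
4 | (1R,2R,4S)-1-methyl-4-(prop-1-en-2-yl)-1,2-bis(triethylsilyloxy)cyclohexane | CC(=C)[C@H]1CC[C@@](C)(O[Si](CC)(CC)CC)[C@H](O[Si](CC)(CC)CC)C1 | intermediate
5 | 1-[(1S,3R,4R)-4-methyl-3,4-bis(triethylsilyloxy)cyclohexyl]ethan-1-one | CC(=O)[C@H]1CC[C@@](C)(O[Si](CC)(CC)CC)[C@H](O[Si](CC)(CC)CC)C1 | intermediate
6 | diethyl 1-[(1S,3R,4R)-4-methyl-3,4-bis(triethylsilyloxy)cyclohexyl]ethenyl phosphate | C=C(OP(=O)(OCC)OCC)[C@H]1CC[C@@](C)(O[Si](CC)(CC)CC)[C@H](O[Si](CC)(CC)CC)C1 | intermediate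
7 | (1R,2R,4S)-4-ethynyl-1-methyl-1,2-bis(triethylsilyloxy)cyclohexane | C#C[C@H]1CC[C@@](C)(O[Si](CC)(CC)CC)[C@H](O[Si](CC)(CC)CC)C1 | intermediate
8 | (1R,2R,5S)-5-ethynyl-2-methyl-2-(triethylsilyloxy)cyclohexan-1-ol | C#C[C@H]1CC[C@@](C)(O[Si](CC)(CC)CC)[C@H](O)C1 | intermediate
9 | {[(1R,2S,4S)-2-bromo-4-ethynyl-1-methylcyclohexyl]oxy}triethylsilane | C#C[C@H]1CC[C@@](C)(O[Si](CC)(CC)CC)[C@@H](Br)C1 | intermediate
10 | geranyl acetate, (2E)-3,7-dimethylocta-2,6-dien-1-yl acetate | CC(C)=CCC/C(C)=C/COC(C)=O | starting material
11 | (2E)-5-[(2R)-3,3-dimethyloxiran-2-yl]-3-methylpent-2-en-1-yl acetate | CC1(C)O[C@@H]1CC/C(C)=C/COC(C)=O | intermediate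
12 | (2E,6S)-6-bromo-7-hydroxy-3,7-dimethyloct-2-en-1-yl acetate | CC(C)(O)[C@@H](Br)CC/C(C)=C/COC(C)=O | intermediate
13 | {(1E)-2-[(1S,3S,4R)-3-bromo-4-methyl-4-(triethylsilyloxy)cyclohexyl]prop-1-en-1-yl}dimethylalane | C/C(=C\[Al](C)C)[C@H]1CC[C@@](C)(O[Si](CC)(CC)CC)[C@@H](Br)C1 | intermediate
14 | (2E,6S)-6-bromo-7-[(dimethylalumanyl)oxy]-3,7-dimethyloct-2-en-1-yl acetate | CC(C)(O[Al](C)C)[C@@H](Br)CC/C(C)=C/COC(C)=O | intermediate
15 | (3S,6E,9E)-3-bromo-10-[(1S,3S,4R)-3-bromo-4-methyl-4-(triethylsilyloxy)cyclohexyl]-2,6-dimethylundeca-6,9-dien-2-ol | C/C(=C\C/C=C(\C)CC[C@H](Br)C(C)(C)O)[C@H]1CC[C@@](C)(O[Si](CC)(CC)CC)[C@@H](Br)C1 | intermediate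
16 | (3S,6R)-3-bromo-6-{(1S,3E)-4-[(1S,3S,4R)-3-bromo-4-methyl-4-(triethylsilyloxy)cyclohexyl]-1-(phenylselanyl)pent-3-en-1-yl}-2,2,6-trimethyltetrahydro-2H-pyran | C/C(=C\C[C@H]([Se]c2ccccc2)[C@@]1(C)CC[C@H](Br)C(C)(C)O1)[C@H]1CC[C@@](C)(O[Si](CC)(CC)CC)[C@@H](Br)C1 | intermediate
17 | selenoxide of 16 (both configurations at selenium) | C/C(=C\C[C@H]([Se](=O)c2ccccc2)[C@@]1(C)CC[C@H](Br)C(C)(C)O1)[C@H]1CC[C@@](C)(O[Si](CC)(CC)CC)[C@@H](Br)C1 | intermediate
18 | {[(1R,2S,4S)-2-bromo-4-{(2E,4E)-5-[(2R,5S)-5-bromo-2,6,6-trimethyltetrahydro-2H-pyran-2-yl]penta-2,4-dien-2-yl}-1-methylcyclohexyl]oxy}triethylsilane | C/C(=C\C=C\[C@@]1(C)CC[C@H](Br)C(C)(C)O1)[C@H]1CC[C@@](C)(O[Si](CC)(CC)CC)[C@@H](Br)C1 | intermediate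
19 | (1R,2S,4S)-2-bromo-4-{(2E,4E)-5-[(2R,5S)-5-bromo-2,6,6-trimethyltetrahydro-2H-pyran-2-yl]penta-2,4-dien-2-yl}-1-methylcyclohexan-1-ol | C/C(=C\C=C\[C@@]1(C)CC[C@H](Br)C(C)(C)O1)[C@H]1CC[C@@](C)(O)[C@@H](Br)C1 | target

Total step count: 13. Longest linear sequence: 11 steps (steps 1–7 and 10–13).

Steps most likely to fail

Step 11. Weak 1,4-induction from B3 would close ring B on both faces of B6, and selenium parked on the D1=D2 alkene would lower conversion. The fallback takes B6 from the chiral pool, closes ring B at O1–B2 and makes the diene by a vinylic coupling. It sets out from 9 and comes back at 18. Alkyne 9 is carboaluminated as in step 10 (alane 13), and the alane is quenched with I2 to give alkenyl iodide F1. Commercial (R)-(−)-linalool (C=C[C@](C)(O)CCC=C(C)C) is cyclised with 2,4,4,6-tetrabromocyclohexa-2,5-dienone in CH2Cl2: bromonium formation at the trisubstituted alkene and attack of the tertiary hydroxyl at the tertiary carbon should give bromo vinyl tetrahydropyran F2 beside its B3 epimer F3, which is removed by chromatography. A Heck reaction of F1 with F2 (Pd(OAc)2, K2CO3, Bu4NCl, DMF) should form the D2–D3 bond and the E D3=D4 alkene, which is 18.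

Step 7. β-Elimination of the axial oxyphosphonium group towards the ring CH2 between C2 and C4, or participation of the vicinal silyloxy oxygen, could outrun SN2 at a carbon that sits next to a fully substituted centre. The fallback replaces phosphonium activation by a discrete sulfonate and a soluble, non-basic bromide. It sets out from 8 and comes back at 9. Tf2O and pyridine in CH2Cl2 at −78 °C should give triflate F4, which is displaced cold with Bu4NBr in toluene (inversion) to give 9.

Step 9. Regiocontrol in the epoxide opening could be lost, with bromide entering at the tertiary carbon. The fallback makes the tertiary bromide on purpose and then moves bromine to C6 through a bromonium ion. It sets out from 11 and comes back at 12. Anhydrous HBr in Et2O at −40 °C should open the epoxide at the tertiary carbon to tertiary bromide F5, with C6 untouched (R). MsCl and pyridine give mesylate F6. In aqueous acetone buffered with NaHCO3 the neighbouring bromine should displace the mesylate from the rear, inverting C6, and water should open the bromonium ion at the tertiary carbon to give 12.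

Further compounds
F1 | step 11 | {[(1R,2S,4S)-2-bromo-4-[(1E)-1-iodoprop-1-en-2-yl]-1-methylcyclohexyl]oxy}triethylsilane | C/C(=C\I)[C@H]1CC[C@@](C)(O[Si](CC)(CC)CC)[C@@H](Br)C1
F2 | step 11 | (3S,6R)-3-bromo-6-ethenyl-2,2,6-trimethyltetrahydro-2H-pyran | C=C[C@@]1(C)CC[C@H](Br)C(C)(C)O1
F3 | step 11 | (3R,6R)-3-bromo-6-ethenyl-2,2,6-trimethyltetrahydro-2H-pyran | C=C[C@@]1(C)CC[C@@H](Br)C(C)(C)O1
F4 | step 7 | (1R,2R,5S)-5-ethynyl-2-methyl-2-(triethylsilyloxy)cyclohexyl trifluoromethanesulfonate | C#C[C@H]1CC[C@@](C)(O[Si](CC)(CC)CC)[C@H](OS(=O)(=O)C(F)(F)F)C1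
F5 | step 9 | (2E,6R)-7-bromo-6-hydroxy-3,7-dimethyloct-2-en-1-yl acetate | CC(C)(Br)[C@H](O)CC/C(C)=C/COC(C)=O
F6 | step 9 | (2E,6R)-7-bromo-3,7-dimethyl-6-(methylsulfonyloxy)oct-2-en-1-yl acetate | CC(C)(Br)[C@H](OS(C)(=O)=O)CC/C(C)=C/COC(C)=O
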